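The route rests on cutting the C1–C4 bond of the cyclobutane, C1 being the quaternary ring carbon that bears the naphthazarin ring, the ester oxygen and the neighbouring CMe2 carbon C2, and C4 the ring CH2. Because C1 is both benzylic and oxygenated, it can be lithiated as a carbamate. A pinacol boronate on C4 then captures it as a five-membered boracycle, and a 1,2-shift of C4 from boron to C1 closes the four-membered ring and sets the quaternary stereocentre in one operation, leaving boron where the oxygen will be. The precursor is the open-chain (R)-benzylic N,N-diisopropylcarbamate ArCH(OCb)–CMe2–CH2–CH2–Bpin, Ar being 1,4,5,8-tetramethoxynaphthalen-2-yl.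

Key step: step 6

Remark 1: naphthazarins interconvert rapidly between their ring tautomers, so the target is one compound whichever ring is drawn as the quinone.
Remark 2: the iridium catalyst is built on the enantiomer of SEGPHOS that delivers the R carbinol; the configuration of 7 would be checked against the racemate.
Remark 3: methyl ethers are kept on the four oxygens because they are inert to the amide base, basic peroxide and alkoxide chemistry; they are removed at the end by two oxidative demethylations, so that no Lewis acid meets the tertiary ester.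

Step 1
Reactants: 1 naphthazarin
Product: 3 1,4,5,8-tetramethoxynaphthalene, via naphthalene-1,4,5,8-tetrol 2 (not isolated)
Conditions: Na2S2O4, NaOH, Me2SO4, Bu4NBr, THF/H2O, N2, rt
Reagents that add atoms: dimethyl sulfate, COS(=O)(=O)OC
Why: Reductive methylation, in which dithionite reduces the quinone to the leuco tetraphenol and its phenoxides undergo Williamson O-methylation under phase transfer before air can reoxidise them.

Step 2
Reactants: 3 1,4,5,8-tetramethoxynaphthalene
Product: 5 1,4,5,8-tetramethoxynaphthalene-2-carbaldehyde, via aryl iminium chloride 4 (not isolated)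
Conditions: POCl3, DMF, CHCl3, reflux; then ice, aq NaOH to pH 7
Reagents that add atoms: N,N-dimethylformamide, CN(C)C=O; water, O
Why: Vilsmeier–Haack formylation, in which the chloroiminium ion attacks the electron-rich ring ortho to a methoxy group (the four free positions are equivalent, so one aldehyde should result) and hydrolysis of the iminium salt gives the aldehyde.

Step 3
Reactants: 5 1,4,5,8-tetramethoxynaphthalene-2-carbaldehyde; 6 1,1-dimethylallene
Product: 7 (1R)-2,2-dimethyl-1-(1,4,5,8-tetramethoxynaphthalen-2-yl)but-3-en-1-ol
Conditions: Ir(η3-C3H5)(SEGPHOS)(C,O-4-cyano-3-nitrobenzoate) (5 mol%, enantiomer chosen for R-7, made from [Ir(cod)Cl]2, SEGPHOS, 4-cyano-3-nitrobenzoic acid, allyl acetate, Cs2CO3), iPrOH (2 equiv), toluene, 50 °C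
Reagents that add atoms: none
Why: Iridium-catalysed transfer-hydrogenative carbonyl tert-prenylation, in which the iridium hydride formed from isopropanol hydrometalates the allene to a 1,1-dimethylallyl iridium species that adds to the aldehyde at its substituted carbon through a closed chair-like transition state, the chiral bisphosphine selecting the aldehyde face that leads to the R carbinol.

Step 4
Reactants: 7 (1R)-2,2-dimethyl-1-(1,4,5,8-tetramethoxynaphthalen-2-yl)but-3-en-1-ol
Product: 9 (1R)-2,2-dimethyl-1-(1,4,5,8-tetramethoxynaphthalen-2-yl)but-3-en-1-yl N,N-diisopropylcarbamate, via sodium alkoxide 8 (not isolated)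
Conditions: NaH, THF, 0 °C; then N,N-diisopropylcarbamoyl chloride, reflux
Reagents that add atoms: N,N-diisopropylcarbamoyl chloride, CC(C)N(C(C)C)C(Cl)=O
Why: O-Carbamoylation of the preformed alkoxide by acyl substitution at the carbamoyl chloride, which leaves the stereocentre untouched and installs the group that later directs lithiation and serves as leaving group.

Step 5
Reactants: 9 (1R)-2,2-dimethyl-1-(1,4,5,8-tetramethoxynaphthalen-2-yl)but-3-en-1-yl N,N-diisopropylcarbamate; 10 pinacolborane
Product: 11 (1R)-2,2-dimethyl-4-(4,4,5,5-tetramethyl-1,3,2-dioxaborolan-2-yl)-1-(1,4,5,8-tetramethoxynaphthalen-2-yl)butyl N,N-diisopropylcarbamate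
Conditions: [Ir(cod)Cl]2 (1.5 mol%), dppm (3 mol%), CH2Cl2, rt
Reagents that add atoms: none
Why: Iridium-catalysed anti-Markovnikov hydroboration of a monosubstituted alkene with pinacolborane, in which the quaternary allylic carbon forces boron onto the terminal carbon while the carbamate and the aryl ethers are inert.

Step 6
Reactants: 11 (1R)-2,2-dimethyl-4-(4,4,5,5-tetramethyl-1,3,2-dioxaborolan-2-yl)-1-(1,4,5,8-tetramethoxynaphthalen-2-yl)butyl N,N-diisopropylcarbamate
Product: 14 pinacol (1S)-2,2-dimethyl-1-(1,4,5,8-tetramethoxynaphthalen-2-yl)cyclobutylboronate, via benzyllithium 12 (not isolated), via borolane ate complex 13 (not isolated)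
Conditions: lithium 2,2,6,6-tetramethylpiperidide (1.5 equiv), THF, −78 °C; then MgBr2·OEt2, MeOH, −78 °C → rt
Reagents that add atoms: none
Why: Proposed new method: the hindered amide base, which does not bind the pinacol boronate, removes the benzylic proton next to the carbamate to give the carbamate-chelated, configurationally stable benzyllithium 12; the boron three atoms along the chain captures it at once on the lithium-bearing face (retention) to give the spiro borolane ate complex 13, and the ring B–CH2 bond then shifts from boron to the benzylic carbon anti to the departing carbamate (inversion), which forms the C1–C4 bond. The closest known reactions are the in situ lithiation–borylation of secondary benzylic carbamates to tertiary boronic esters and the ring-contracting 1,2-metalate shifts of cyclic boronate complexes. The cyclobutane is closed by ring contraction and not by direct four-membered cyclisation: a favourable five-membered closure at boron, helped by the gem-dimethyl group, is followed by transfer of one ring carbon from boron to carbon, the strain being paid for by loss of the carbamate. The quaternary stereocentre is controlled by the substrate alone, the R carbinol configuration of 11 being relayed through retention, retention and inversion to S-14. The step needs migration of carbon in preference to a pinacol oxygen and no leakage through free benzyllithium: the ring CH2 is the only carbon ligand on boron that can migrate, the borolane can twist to bring that bond nearly anti to the C–O bond, and MgBr2/MeOH activates the carbamate and protonates any benzyllithium set free by reversal before it can racemise.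

Step 7
Reactants: 14 pinacol (1S)-2,2-dimethyl-1-(1,4,5,8-tetramethoxynaphthalen-2-yl)cyclobutylboronate
Product: 15 (1R)-2,2-dimethyl-1-(1,4,5,8-tetramethoxynaphthalen-2-yl)cyclobutan-1-ol
Conditions: 30% H2O2, 2 M NaOH, THF, 0 °C → rt
Reagents that add atoms: hydrogen peroxide, OO
Why: Oxidation of a tertiary boronic ester with basic hydrogen peroxide, in which hydroperoxide adds to boron and the cyclobutyl carbon migrates to oxygen with retention, so that S-14 gives R-15 (same spatial arrangement, changed priorities).

Step 8
Reactants: 16 angelic acid (two molecules are consumed for each molecule of anhydride)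
Product: 17 angelic anhydride
Conditions: DCC (0.5 equiv relative to 16), CH2Cl2, 0 °C → rt
Reagents that add atoms: angelic acid (the second molecule of 16, which supplies the second acyl group), C/C=C(/C)C(=O)O
Why: Carbodiimide dehydration of a carboxylic acid to its symmetrical anhydride, in which one molecule of 16 adds to DCC to give the O-acylisourea and a second molecule of 16 acylates at that activated carbonyl with loss of the urea, all under neutral conditions that avoid the base- or nucleophile-promoted Z to E isomerisation to the tiglate.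

Step 9
Reactants: 15 (1R)-2,2-dimethyl-1-(1,4,5,8-tetramethoxynaphthalen-2-yl)cyclobutan-1-ol; 17 angelic anhydride
Product: 19 (1R)-2,2-dimethyl-1-(1,4,5,8-tetramethoxynaphthalen-2-yl)cyclobutyl (Z)-2-methylbut-2-enoate, via lithium alkoxide 18 (not isolated)
Conditions: LiN(SiMe3)2, THF, −78 → 0 °C; then 17, 0 °C → rt
Reagents that add atoms: none
Why: Acylation of a preformed lithium tertiary alkoxide by the symmetrical anhydride (addition–elimination) in the absence of any nucleophilic amine catalyst, so the Z geometry should be kept and the stereocentre is not involved.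

Step 10
Reactants: 19 (1R)-2,2-dimethyl-1-(1,4,5,8-tetramethoxynaphthalen-2-yl)cyclobutyl (Z)-2-methylbut-2-enoate
Product: 20 (1R)-1-(1,4-dimethoxy-5,8-dioxo-5,8-dihydronaphthalen-2-yl)-2,2-dimethylcyclobutyl (Z)-2-methylbut-2-enoate
Conditions: (NH4)2Ce(NO3)6, MeCN/H2O, 0 °C
Reagents that add atoms: water, O
Why: Oxidative demethylation of a para-dimethoxyarene (one-electron oxidation, water attack at the methoxy-bearing carbons, loss of methanol), expected in the ring remote from the bulky cyclobutyl ester; which ring reacts first does not matter because step 11 oxidises the other one as well, and the enoate and the ester are inert at 0 °C.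

Step 11
Reactants: 20 (1R)-1-(1,4-dimethoxy-5,8-dioxo-5,8-dihydronaphthalen-2-yl)-2,2-dimethylcyclobutyl (Z)-2-methylbut-2-enoate
Product: 22 (1R)-1-(5,8-dihydroxy-1,4-dioxo-1,4-dihydronaphthalen-2-yl)-2,2-dimethylcyclobutyl (Z)-2-methylbut-2-enoate, via naphthodiquinone 21 (not isolated)
Conditions: AgO, 6 M HNO3, dioxane, rt, a few minutes; then aq Na2S2O4
Reagents that add atoms: water, O
Why: A second oxidative demethylation with the stronger oxidant AgO turns the deactivated dimethoxy ring into a second quinone, and dithionite reduces the diquinone by two electrons to the hydrogen-bonded naphthazarin, so the tertiary ester never meets a Lewis acid.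

Compound list
1 | naphthazarin (5,8-dihydroxynaphthalene-1,4-dione) | O=C1C=CC(=O)c2c(O)ccc(O)c12 | starting material
2 | naphthalene-1,4,5,8-tetrol (present as its sodium salt) | Oc1ccc(O)c2c(O)ccc(O)c12 | intermediate
3 | 1,4,5,8-tetramethoxynaphthalene | COc1ccc(OC)c2c(OC)ccc(OC)c12 | intermediate
4 | N,N-dimethyl-1-(1,4,5,8-tetramethoxynaphthalen-2-yl)methaniminium chloride | COc1cc(C=[N+](C)C)c(OC)c2c(OC)ccc(OC)c12.[Cl-] | intermediate
5 | 1,4,5,8-tetramethoxynaphthalene-2-carbaldehyde | COc1cc(C=O)c(OC)c2c(OC)ccc(OC)c12 | intermediate
6 | 1,1-dimethylallene (3-methylbuta-1,2-diene) | CC(C)=C=C | starting material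
7 | (1R)-2,2-dimethyl-1-(1,4,5,8-tetramethoxynaphthalen-2-yl)but-3-en-1-ol | COc1cc([C@H](O)C(C)(C)C=C)c(OC)c2c(OC)ccc(OC)c12 | intermediate
8 | sodium (1R)-2,2-dimethyl-1-(1,4,5,8-tetramethoxynaphthalen-2-yl)but-3-en-1-olate | COc1cc([C@H]([O-])C(C)(C)C=C)c(OC)c2c(OC)ccc(OC)c12.[Na+] | intermediate
9 | (1R)-2,2-dimethyl-1-(1,4,5,8-tetramethoxynaphthalen-2-yl)but-3-en-1-yl N,N-diisopropylcarbamate | COc1cc([C@H](OC(=O)N(C(C)C)C(C)C)C(C)(C)C=C)c(OC)c2c(OC)ccc(OC)c12 | intermediate
10 | pinacolborane | CC1(C)OBOC1(C)C | starting material
11 | (1R)-2,2-dimethyl-4-(4,4,5,5-tetramethyl-1,3,2-dioxaborolan-2-yl)-1-(1,4,5,8-tetramethoxynaphthalen-2-yl)butyl N,N-diisopropylcarbamate | COc1cc([C@H](OC(=O)N(C(C)C)C(C)C)C(C)(C)CCB2OC(C)(C)C(C)(C)O2)c(OC)c2c(OC)ccc(OC)c12 | intermediate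
12 | alpha-lithiated carbamate of 11 (benzyllithium, lithium in the place of the benzylic hydrogen) | COc1cc([C@]([Li])(OC(=O)N(C(C)C)C(C)C)C(C)(C)CCB2OC(C)(C)C(C)(C)O2)c(OC)c2c(OC)ccc(OC)c12 | intermediate
13 | lithium spiro borolane ate complex (boron bonded to the benzylic carbon, the chain CH2 and the pinacol oxygens) | [Li+].COc1cc([C@]2(OC(=O)N(C(C)C)C(C)C)C(C)(C)CC[B-]23OC(C)(C)C(C)(C)O3)c(OC)c4c(OC)ccc(OC)c14 | intermediate
14 | pinacol (1S)-2,2-dimethyl-1-(1,4,5,8-tetramethoxynaphthalen-2-yl)cyclobutylboronate | CC1(C)OB(OC1(C)C)[C@]2(c3cc(OC)c4c(OC)ccc(OC)c4c3OC)CCC2(C)C | intermediate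
15 | (1R)-2,2-dimethyl-1-(1,4,5,8-tetramethoxynaphthalen-2-yl)cyclobutan-1-ol | O[C@]1(c2cc(OC)c3c(OC)ccc(OC)c3c2OC)CCC1(C)C | intermediate
16 | angelic acid ((Z)-2-methylbut-2-enoic acid) | C/C=C(/C)C(=O)O | starting material
17 | angelic anhydride | C/C=C(/C)C(=O)OC(=O)/C(C)=C\C | intermediate
18 | lithium (1R)-2,2-dimethyl-1-(1,4,5,8-tetramethoxynaphthalen-2-yl)cyclobutan-1-olate | [Li+].[O-][C@]1(c2cc(OC)c3c(OC)ccc(OC)c3c2OC)CCC1(C)C | intermediate
19 | (1R)-2,2-dimethyl-1-(1,4,5,8-tetramethoxynaphthalen-2-yl)cyclobutyl (Z)-2-methylbut-2-enoate | C/C=C(/C)C(=O)O[C@]1(c2cc(OC)c3c(OC)ccc(OC)c3c2OC)CCC1(C)C | intermediate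
20 | (1R)-1-(1,4-dimethoxy-5,8-dioxo-5,8-dihydronaphthalen-2-yl)-2,2-dimethylcyclobutyl (Z)-2-methylbut-2-enoate | C/C=C(/C)C(=O)O[C@]1(c2cc(OC)c3C(=O)C=CC(=O)c3c2OC)CCC1(C)C | intermediate
21 | (1R)-2,2-dimethyl-1-(1,4,5,8-tetraoxo-1,4,5,8-tetrahydronaphthalen-2-yl)cyclobutyl (Z)-2-methylbut-2-enoate | C/C=C(/C)C(=O)O[C@]1(C2=CC(=O)C3=C(C2=O)C(=O)C=CC3=O)CCC1(C)C | intermediate
22 | (1R)-1-(5,8-dihydroxy-1,4-dioxo-1,4-dihydronaphthalen-2-yl)-2,2-dimethylcyclobutyl (Z)-2-methylbut-2-enoate | C/C=C(/C)C(=O)O[C@]1(C2=CC(=O)c3c(O)ccc(O)c3C2=O)CCC1(C)C | target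

Total step count: 11. Longest linear sequence: 10 steps (steps 1 to 7 and 9 to 11); step 8 is a one-step side branch that converts two molecules of 16 into one of 17.

Steps most likely to fail

Step 6 (carries the new method). What may go wrong: proton removal at a ring position or next to boron instead of at the benzylic carbon, migration of a pinacol oxygen in place of the ring carbon, or reversal of the ate complex with loss of configuration. The fallback uses known chemistry, sets out from 3 and returns at 15. Bromination of 3 with N-bromosuccinimide in CH2Cl2 should give 2-bromo-1,4,5,8-tetramethoxynaphthalene F1. Bromine–lithium exchange with n-BuLi in THF at −78 °C gives 2-lithio-1,4,5,8-tetramethoxynaphthalene F2, which is added to commercial 2,2-dimethylcyclobutanone (CC1(C)CCC1=O) to give racemic 2,2-dimethyl-1-(1,4,5,8-tetramethoxynaphthalen-2-yl)cyclobutan-1-ol F3. Preparative chromatography on a chiral stationary phase then supplies the R enantiomer 15. The ring is bought ready-made and the stereocentre comes from a resolution instead of a stereospecific shift; steps 2 to 7 are then not needed.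

Step 9. What may go wrong: acylation of the crowded tertiary alkoxide that is too slow, and isomerisation of the Z enoate to the E isomer under basic conditions. The fallback sets out from 15 and returns at 19. The lithium alkoxide 18 is acylated with the smaller and more electrophilic 2-[bis(2,2,2-trifluoroethoxy)phosphoryl]propanoyl chloride to give (1R)-2,2-dimethyl-1-(1,4,5,8-tetramethoxynaphthalen-2-yl)cyclobutyl 2-[bis(2,2,2-trifluoroethoxy)phosphoryl]propanoate F4. A Still–Gennari olefination (KN(SiMe3)2, 18-crown-6, acetaldehyde, THF, −78 °C) then builds the Z trisubstituted double bond under kinetic control and should give 19.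

Step 11. What may go wrong: ionisation of the tertiary benzylic ester or over-oxidation in the acidic oxidising medium. The fallback sets out from 20 and returns at 22 without any new compound (F0). It is a non-oxidative, chelation-directed ether cleavage with BCl3 in CH2Cl2 at −78 °C: both methoxy groups of 20 lie peri to a quinone carbonyl, so boron chelation should deliver chloride to the methyl groups at low temperature, and aqueous work-up should give 22 directly.

Further compounds
F1 | step 6 | 2-bromo-1,4,5,8-tetramethoxynaphthalene | COc1cc(Br)c(OC)c2c(OC)ccc(OC)c12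
F2 | step 6 | 2-lithio-1,4,5,8-tetramethoxynaphthalene | COc1cc([Li])c(OC)c2c(OC)ccc(OC)c12
F3 | step 6 | racemic 2,2-dimethyl-1-(1,4,5,8-tetramethoxynaphthalen-2-yl)cyclobutan-1-ol | OC1(c2cc(OC)c3c(OC)ccc(OC)c3c2OC)CCC1(C)C
F4 | step 9 | (1R)-2,2-dimethyl-1-(1,4,5,8-tetramethoxynaphthalen-2-yl)cyclobutyl 2-[bis(2,2,2-trifluoroethoxy)phosphoryl]propanoate (both epimers at the phosphonate-bearing carbon) | CC(C(=O)O[C@]1(c2cc(OC)c3c(OC)ccc(OC)c3c2OC)CCC1(C)C)P(=O)(OCC(F)(F)F)OCC(F)(F)F
F0 | step 11 | none | none
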